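The route rests on cutting the C2–C3 bond of ring C. C2 is a bare CH2 on O1 of ring A, that is, a latent aryl methyl ether. C3 lies between the C4 carbonyl and ring B, that is, a latent donor/acceptor carbene. A chiral dirhodium carboxylate turns an open-chain α-aryl-α-diazoketone (a 2-methoxy diazodeoxybenzoin carrying the geranyl chain and three silyl ethers) into the chroman-4-one by insertion of C3 into a methoxy C–H bond. One neutral operation makes the C–C bond, closes ring C and sets the base-labile C3 stereocentre. The precursor comes from ketone α-arylation and diazo transfer; mild desilylation ends the synthesis.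

Key step: step 6

Assumption: the sense of induction of Rh2(S-PTAD)4, dirhodium tetrakis[(S)-(1-adamantyl)(N-phthalimido)acetate], in step 6 cannot be read off a close analogue. The (S)-catalyst is written for the (3R) product, and its mirror image Rh2(R-PTAD)4 is taken if a trial run shows the opposite sense.

Step 1
Reactants: 1 4,6-dibromoresorcinol (4,6-dibromobenzene-1,3-diol)
Product: 2 1,5-dibromo-2,4-bis(tert-butyldimethylsilyloxy)benzene
Conditions: TBSCl (2.4 equiv), imidazole, DMF, rt
Reagents that add atoms: tert-butyldimethylsilyl chloride (TBSCl), CC(C)(C)[Si](C)(C)Cl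
Why: Standard imidazole-promoted silylation of phenols, silyl ethers being chosen because they offer the later carbene no C–H bond next to oxygen and can be removed with fluoride under non-basic conditions.

Step 2
Reactants: 2 1,5-dibromo-2,4-bis(tert-butyldimethylsilyloxy)benzene, 3 geranyl bromide [(2E)-1-bromo-3,7-dimethylocta-2,6-diene]
Product: 6 1-bromo-2,4-bis(tert-butyldimethylsilyloxy)-5-[(2E)-3,7-dimethylocta-2,6-dien-1-yl]benzene, via aryllithium 4 (not isolated), via arylcopper 5 (not isolated)
Conditions: n-BuLi (1.0 equiv), THF, −78 °C; CuBr·SMe2 (1.0 equiv), −78 to −40 °C; 3, −40 to 0 °C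
Reagents that add atoms: none
Why: Bromine–lithium exchange followed by copper-mediated allylic substitution, in which the two equivalent bromines of 2 give a single aryllithium, early transmetalation to copper forestalls the retro-Brook O-to-C silyl shift, and attack at the unhindered primary carbon of 3 (SN2) keeps the E-alkene.

Step 3
Reactants: 7 1-(4-hydroxy-2-methoxyphenyl)ethan-1-one (4'-hydroxy-2'-methoxyacetophenone)
Product: 8 1-[4-(tert-butyldimethylsilyloxy)-2-methoxyphenyl]ethan-1-one
Conditions: TBSCl, imidazole, DMF, rt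
Reagents that add atoms: tert-butyldimethylsilyl chloride (TBSCl), CC(C)(C)[Si](C)(C)Cl
Why: Standard phenol silylation, which masks the only acidic O–H of the ketone partner before enolate chemistry and leaves the 2-methoxy group as the future C2.

Step 4
Reactants: 6 1-bromo-2,4-bis(tert-butyldimethylsilyloxy)-5-geranylbenzene, 8 1-[4-(tert-butyldimethylsilyloxy)-2-methoxyphenyl]ethan-1-one
Product: 9 1-[4-(tert-butyldimethylsilyloxy)-2-methoxyphenyl]-2-{2,4-bis(tert-butyldimethylsilyloxy)-5-[(2E)-3,7-dimethylocta-2,6-dien-1-yl]phenyl}ethan-1-one (the deoxybenzoin)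
Conditions: Pd2(dba)3 (2 mol %), XPhos (8 mol %), K3PO4, toluene, 100 °C
Reagents that add atoms: none
Why: Palladium-catalysed ketone α-arylation, in which the enolate of the methyl ketone couples with the aryl bromide on a zerovalent palladium/bulky biaryl phosphine catalyst, the weak base K3PO4 spares the aryl silyl ethers and the ortho-substituted aryl group stops the reaction at monoarylation.

Step 5
Reactants: 9 the deoxybenzoin
Product: 10 2-diazo-1-[4-(tert-butyldimethylsilyloxy)-2-methoxyphenyl]-2-{2,4-bis(tert-butyldimethylsilyloxy)-5-[(2E)-3,7-dimethylocta-2,6-dien-1-yl]phenyl}ethan-1-one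
Conditions: p-ABSA, DBU, dry MeCN/THF, 0 °C to rt
Reagents that add atoms: 4-acetamidobenzenesulfonyl azide (p-ABSA), CC(=O)Nc1ccc(cc1)S(=O)(=O)N=[N+]=[N-]
Why: Regitz diazo transfer, which works directly because the methylene flanked by the aroyl group and ring B is acidic enough for DBU, water being excluded to protect the aryl silyl ethers.

Step 6
Reactants: 10 the α-aryl-α-diazoketone
Product: 11 (3R)-7-(tert-butyldimethylsilyloxy)-3-{2,4-bis(tert-butyldimethylsilyloxy)-5-[(2E)-3,7-dimethylocta-2,6-dien-1-yl]phenyl}-2,3-dihydro-4H-chromen-4-one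
Conditions: Rh2(S-PTAD)4 (1 mol %), 2,2-dimethylbutane, 4 Å molecular sieves, reflux (50 °C), slow syringe-pump addition of 10, high dilution
Reagents that add atoms: none
Why: The catalyst expels N2 from 10 to give a rhodium-bound donor/acceptor carbene at C3 (donor ring B, acceptor C4=O), whose empty orbital takes up a C–H bond of the neighbouring ring A methoxy group in a concerted, hydride-transfer-like three-centre insertion that makes the C2–C3 and C3–H bonds at once. The closest known reaction types are the dirhodium-catalysed cyclisation of 2-alkoxyaryl α-diazoketones to chroman-4-ones and the insertion of donor/acceptor carbenes into methyl ethers. Ring C closes by 1,6-insertion through a six-membered transition state in which C4, C4a, C8a and O1 are already linked and held by ring A, so that only the methoxy carbon has to reach C3. The only new stereocentre, C3, is set by the chiral carboxylate pocket of the catalyst, which leaves one face of the carbene open to the methoxy group, and it should survive because the medium is neutral and aprotic. The step needs selectivity for O–CH3 over the chain alkenes, the silyl groups and ylide formation. Donor/acceptor carbenes are sluggish towards trisubstituted alkenes and high dilution disfavours bimolecular paths, the meta-placed geranyl chain is out of intramolecular reach, the silylated 2'-oxygen offers no C–H next to oxygen for a faster 1,5-insertion, and a methyl oxonium ylide has no easy 1,2- or 2,3-shift and should revert.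

Step 7
Reactants: 11 the tris-silyl (3R)-isoflavanone
Product: 12 (3R)-3-{5-[(2E)-3,7-dimethylocta-2,6-dien-1-yl]-2,4-dihydroxyphenyl}-7-hydroxy-2,3-dihydro-4H-chromen-4-one (target)
Conditions: KHF2 (excess), MeOH/THF, rt; neutral work-up
Reagents that add atoms: none
Why: Fluoride-mediated desilylation of aryl silyl ethers under weakly acidic conditions, with no base strong enough to enolise C3 and no acid strong enough to cyclise the geranyl chain onto the 4'-hydroxyl.

Compound list
1 | 4,6-dibromoresorcinol | Oc1cc(O)c(Br)cc1Br | starting material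
2 | 1,5-dibromo-2,4-bis(tert-butyldimethylsilyloxy)benzene | CC(C)(C)[Si](C)(C)Oc1cc(O[Si](C)(C)C(C)(C)C)c(Br)cc1Br | intermediate
3 | geranyl bromide, (2E)-1-bromo-3,7-dimethylocta-2,6-diene | CC(C)=CCC/C(C)=C/CBr | starting material
4 | [5-bromo-2,4-bis(tert-butyldimethylsilyloxy)phenyl]lithium | [Li]c1cc(Br)c(O[Si](C)(C)C(C)(C)C)cc1O[Si](C)(C)C(C)(C)C | intermediate
5 | [5-bromo-2,4-bis(tert-butyldimethylsilyloxy)phenyl]copper | [Cu]c1cc(Br)c(O[Si](C)(C)C(C)(C)C)cc1O[Si](C)(C)C(C)(C)C | intermediate
6 | 1-bromo-2,4-bis(tert-butyldimethylsilyloxy)-5-[(2E)-3,7-dimethylocta-2,6-dien-1-yl]benzene | CC(C)=CCC/C(C)=C/Cc1cc(Br)c(O[Si](C)(C)C(C)(C)C)cc1O[Si](C)(C)C(C)(C)C | intermediate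
7 | 1-(4-hydroxy-2-methoxyphenyl)ethan-1-one | COc1cc(O)ccc1C(C)=O | starting material
8 | 1-[4-(tert-butyldimethylsilyloxy)-2-methoxyphenyl]ethan-1-one | COc1cc(O[Si](C)(C)C(C)(C)C)ccc1C(C)=O | intermediate
9 | deoxybenzoin: 1-[4-(tert-butyldimethylsilyloxy)-2-methoxyphenyl]-2-[2,4-bis(tert-butyldimethylsilyloxy)-5-geranylphenyl]ethan-1-one | CC(C)=CCC/C(C)=C/Cc1cc(CC(=O)c2ccc(O[Si](C)(C)C(C)(C)C)cc2OC)c(O[Si](C)(C)C(C)(C)C)cc1O[Si](C)(C)C(C)(C)C | intermediate
10 | 2-diazo derivative of 9 (α-aryl-α-diazoketone) | CC(C)=CCC/C(C)=C/Cc1cc(C(=[N+]=[N-])C(=O)c2ccc(O[Si](C)(C)C(C)(C)C)cc2OC)c(O[Si](C)(C)C(C)(C)C)cc1O[Si](C)(C)C(C)(C)C | intermediate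
11 | (3R)-7,2',4'-tris(tert-butyldimethylsilyloxy)-5'-geranylisoflavanone | CC(C)=CCC/C(C)=C/Cc1cc([C@@H]2COc3cc(O[Si](C)(C)C(C)(C)C)ccc3C2=O)c(O[Si](C)(C)C(C)(C)C)cc1O[Si](C)(C)C(C)(C)C | intermediate
12 | (3R)-7,2',4'-trihydroxy-5'-geranylisoflavanone (CNP0142504.1) | CC(C)=CCC/C(C)=C/Cc1cc([C@@H]2COc3cc(O)ccc3C2=O)c(O)cc1O | target

Total steps: 7. Longest linear sequence: 6 (steps 1, 2, 4, 5, 6, 7).

Steps most likely to fail

Step 6. The carbene may be diverted by attack of the methoxy oxygen with methyl transfer, by bimolecular reaction at the chain alkenes or by Wolff rearrangement, or the facial selectivity may be poor.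
- The fallback sets out from 9 and comes back at 11; it gives up the insertion and sets C3 after ring closure.
- The methyl ether ortho to the carbonyl is cleaved under chelation control with MgI2·OEt2 (toluene/Et2O, 60 °C) to the 2-hydroxy deoxybenzoin F1.
- α-Methylenation with paraformaldehyde and iPr2NH·CF3CO2H (THF, reflux), followed by oxa-Michael closure on brief exposure to Et3N, gives the racemic tris-silyl isoflavanone F2.
- Asymmetric transfer hydrogenation with dynamic kinetic resolution uses RuCl[(R,R)-TsDPEN](p-cymene), HCO2H/Et3N, EtOAc, rt. C3 epimerises faster than the ketone is reduced, and this should give the cis-(3R,4R)-isoflavan-4-ol F3.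
- Dess–Martin periodinane (CH2Cl2, 0 °C) returns the ketone 11 without touching C3.

Step 2. O-to-C silyl migration may occur in the ortho-lithiated silyl ether, both bromines may exchange, or allylic transposition may occur in the copper step.
- The fallback sets out from 2 and comes back at 6 with reversed polarity.
- A Stille coupling joins 2 as the electrophile with one equivalent of (E)-geranyltributylstannane (Pd(PPh3)4, DMF, 80 °C), so that no organolithium is formed.
- The more hindered, more electron-rich product should react more slowly than 2.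
- No compound outside the list is made (F0).

Step 4. Oxidative addition and reductive elimination may be sluggish at the hindered, electron-rich bromide, and silyl groups may be lost or migrate under base at high temperature.
- The fallback sets out from 8 and 6 and comes back at 10, bypassing 9 and step 5.
- Ketone 8 is trifluoroacetylated (LiHMDS, THF, −78 °C; CF3CO2CH2CF3) to the trifluoromethyl 1,3-diketone F4.
- Detrifluoroacetylative diazo transfer (MsN3, Et3N, H2O, MeCN) converts F4 into the diazomethyl ketone F5.
- Bromide 6 is turned into the aryl iodide F6 (n-BuLi, THF, −78 °C; I2).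
- Palladium-catalysed C–H arylation of the acyldiazomethane with retention of the diazo group (Pd(PPh3)4, Ag2CO3, Et3N, toluene, rt) joins the two halves directly as 10.

Further compounds
F1 | step 6 | 1-[4-(tert-butyldimethylsilyloxy)-2-hydroxyphenyl]-2-[2,4-bis(tert-butyldimethylsilyloxy)-5-geranylphenyl]ethan-1-one | CC(C)=CCC/C(C)=C/Cc1cc(CC(=O)c2ccc(O[Si](C)(C)C(C)(C)C)cc2O)c(O[Si](C)(C)C(C)(C)C)cc1O[Si](C)(C)C(C)(C)C
F2 | step 6 | racemic 7,2',4'-tris(tert-butyldimethylsilyloxy)-5'-geranylisoflavanone | CC(C)=CCC/C(C)=C/Cc1cc(C2COc3cc(O[Si](C)(C)C(C)(C)C)ccc3C2=O)c(O[Si](C)(C)C(C)(C)C)cc1O[Si](C)(C)C(C)(C)C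
F3 | step 6 | cis-(3R,4R)-7,2',4'-tris(tert-butyldimethylsilyloxy)-5'-geranylisoflavan-4-ol | CC(C)=CCC/C(C)=C/Cc1cc([C@@H]2COc3cc(O[Si](C)(C)C(C)(C)C)ccc3[C@@H]2O)c(O[Si](C)(C)C(C)(C)C)cc1O[Si](C)(C)C(C)(C)C
F0 | step 2 | none | none
F4 | step 4 | 4,4,4-trifluoro-1-[4-(tert-butyldimethylsilyloxy)-2-methoxyphenyl]butane-1,3-dione | COc1cc(O[Si](C)(C)C(C)(C)C)ccc1C(=O)CC(=O)C(F)(F)F
F5 | step 4 | 2-diazo-1-[4-(tert-butyldimethylsilyloxy)-2-methoxyphenyl]ethan-1-one | COc1cc(O[Si](C)(C)C(C)(C)C)ccc1C(=O)C=[N+]=[N-]
F6 | step 4 | 1-iodo-2,4-bis(tert-butyldimethylsilyloxy)-5-[(2E)-3,7-dimethylocta-2,6-dien-1-yl]benzene | CC(C)=CCC/C(C)=C/Cc1cc(I)c(O[Si](C)(C)C(C)(C)C)cc1O[Si](C)(C)C(C)(C)C
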